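**Plan**

1. Each half is a 2-benzoxepine lactone (C1 lactone C=O, O2, C3H2, C4–CO2R, C5=, C5a, C6–iPr, C7, C8, C9, C9a; these locants are used for the same carbons throughout). The cuts are: the ester between the C4 acid of the diol half and the C9–CH2OH of the other half; both C9 diols back to C9=CH2 and on to a C9 ketone; the lactone C1–O2 bond; then C7–C8 and C5a–C9a together.
2. Enabling feature: C9a lies between the lactone carbonyl C1 and C9. With C9 as a ketone, C8–C9–C9a is the γ,α-dinucleophile of an acetoacetate ester, and C7–C6–C5a is the C=O, α- and β-carbon of an α-isopropyl dienal whose δ-carbon (C4) is already fully substituted.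
3. Forward: dienal 9 (four steps) and tert-butyl acetoacetate give, by amine-catalysed Michael/aldol condensation, the cyclohexane ring carrying the whole C15 skeleton. The seven-membered lactone ring then closes by acylketene capture; methylenation and dihydroxylation complete C9.
4. The sequence is run twice with pseudo-enantiomeric catalysts. Acid 20 and diol 29 are joined by Yamaguchi esterification, and the last diol is made in the final step under neutral conditions.
5. Stereochemistry: C5a from the catalyst; C6 and C9a by equilibration (all three ring substituents equatorial); C9 by osmylation from the equatorial face; alkene geometry from the olefination/condensation steps and from the ring.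

Key step: step 5

Remark: read as written, the diol half is (5aS,6R,9S,9aS) and the O-acylated half is (5aR,6S,9R,9aR), so the two bicycles have opposite handedness; each is made from the same achiral precursors with one of two pseudo-enantiomeric catalysts, whose assignment to the two series follows the usual shielding model and would simply be exchanged if the sense proved reversed.

**Step 1**
Reactants: 1 tert-butyl 2-(diethoxyphosphoryl)acetate; 2 formaldehyde (37% aqueous); 3 2,2-dimethoxyacetaldehyde (60% aqueous)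
Product: 5 tert-butyl (2E)-2-(hydroxymethyl)-4,4-dimethoxybut-2-enoate, via hydroxymethyl phosphonate 4 (not isolated)
Conditions: 2 (1.0 equiv), K2CO3 (0.1 equiv), H2O/THF, 0 °C; then 3 (1.5 equiv), K2CO3 (2 equiv), rt
Reagents that add atoms: none
Why: Villieras-type hydroxymethylation of the phosphonoacetate followed by Horner–Wadsworth–Emmons olefination of the activated aldehyde 3 should give the trisubstituted enoate, the α-branched phosphonate placing the acetal carbon trans to the ester (E), any Z isomer being removed by chromatography.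

**Step 2**
Reactants: 5 tert-butyl (2E)-2-(hydroxymethyl)-4,4-dimethoxybut-2-enoate
Product: 6 tert-butyl (2E)-2-({[tert-butyl(diphenyl)silyl]oxy}methyl)-4,4-dimethoxybut-2-enoate
Conditions: TBDPSCl, imidazole, DMF, rt
Reagents that add atoms: tert-butyl(chloro)diphenylsilane, CC(C)(C)[Si](Cl)(c1ccccc1)c1ccccc1
Why: standard silylation of a primary allylic alcohol; the acid-stable silyl ether keeps the hydroxyl from closing onto the aldehyde freed in step 3 (lactol, then furan) and from oxa-Michael addition later.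

**Step 3**
Reactants: 6 tert-butyl (2E)-2-({[tert-butyl(diphenyl)silyl]oxy}methyl)-4,4-dimethoxybut-2-enoate
Product: 7 tert-butyl (2E)-2-({[tert-butyl(diphenyl)silyl]oxy}methyl)-4-oxobut-2-enoate
Conditions: p-TsOH·H2O (cat.), acetone/H2O (10:1), rt
Reagents that add atoms: water, O
Why: mild acid-catalysed acetal hydrolysis (transacetalisation to acetone) should leave the tert-butyl ester, the silyl ether and the alkene geometry untouched.

**Step 4**
Reactants: 7 tert-butyl (2E)-2-({[tert-butyl(diphenyl)silyl]oxy}methyl)-4-oxobut-2-enoate; 8 3-methylbutanal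
Product: 9 tert-butyl (2E,4E)-2-({[tert-butyl(diphenyl)silyl]oxy}methyl)-5-formyl-6-methylhepta-2,4-dienoate
Conditions: pyrrolidine (20 mol%), 4-(dimethylamino)benzoic acid (20 mol%), CH2Cl2, rt, 8 (1.5 equiv) added slowly
Reagents that add atoms: none
Why: amine-catalysed cross-aldol (Mannich-type) condensation, in which 7 has no enolisable α-hydrogen and acts as the iminium electrophile while the enamine of 8 is the only donor; elimination should give the thermodynamic (E)-α-isopropyl enal.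

**Step 5**
Reactants: 9 tert-butyl (2E,4E)-2-({[tert-butyl(diphenyl)silyl]oxy}methyl)-5-formyl-6-methylhepta-2,4-dienoate; 10 tert-butyl 3-oxobutanoate
Product: 13 tert-butyl (1S,5S,6S)-6-[(1E)-3-tert-butoxy-2-({[tert-butyl(diphenyl)silyl]oxy}methyl)-3-oxoprop-1-en-1-yl]-2-oxo-5-(propan-2-yl)cyclohex-3-ene-1-carboxylate, via Michael adduct aldehyde 11 (not isolated), via aldol 12 (not isolated)
Conditions: 9-amino-9-deoxy-epi-quinine (20 mol%), TFA (40 mol%), 10 (1.5 equiv), toluene, 40 °C; then 4 Å MS, 60 °C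
Reagents that add atoms: none
Why: The primary amine of the catalyst condenses with dienal 9 to an iminium ion and the enol of 10 adds through its doubly activated carbon to the β-carbon (C5a–C9a bond), hydrolysis giving aldehyde 11; the amine then turns the methyl ketone into its enamine, whose terminal carbon (C8) attacks the aldehyde carbon (C7) to give aldol 12, which loses water to enone 13. The closest known reaction type is the amine-catalysed Michael/aldol condensation of β-keto esters with enals (organocatalytic Robinson- or Hagemann-type [3+3] cyclohexenone annulation), run here with a cinchona primary amine as is usual for α-branched enals. Only the cyclohexane ring closes in this step, by a 6-(enolendo)-exo-trig aldol addition; the seven-membered ring is left for step 8. C5a is set by the catalyst, which shields one face of the iminium ion; C9a (between ketone and ester) and C6 (α to the aldehyde in 11, γ to the enone in 13, mobile through enamine and dienamine) equilibrate, so that the three neighbouring substituents should end all-trans and equatorial. The step needs 1,4- over 1,6-addition and attack on the enal and not on the enoate: the δ-carbon carries the ester and the silyloxymethyl group and is blocked, and only the enal is activated as an iminium ion.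

**Step 6**
Reactants: 13 tert-butyl (1S,5S,6S)-6-[(1E)-3-tert-butoxy-2-({[tert-butyl(diphenyl)silyl]oxy}methyl)-3-oxoprop-1-en-1-yl]-2-oxo-5-(propan-2-yl)cyclohex-3-ene-1-carboxylate
Product: 14 tert-butyl (1S,5R,6S)-6-[(1E)-3-tert-butoxy-2-({[tert-butyl(diphenyl)silyl]oxy}methyl)-3-oxoprop-1-en-1-yl]-2-oxo-5-(propan-2-yl)cyclohexane-1-carboxylate
Conditions: H2 (3 atm), RhCl(PPh3)3 (5 mol%), benzene, rt
Reagents that add atoms: none
Why: homogeneous hydrogenation should reduce the cis-disubstituted ring alkene and leave the trisubstituted, ester-conjugated side-chain alkene and its allylic C–O bond alone; no stereocentre is made and C6 is fixed from here on.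

**Step 7**
Reactants: 14 tert-butyl (1S,5R,6S)-6-[(1E)-3-tert-butoxy-2-({[tert-butyl(diphenyl)silyl]oxy}methyl)-3-oxoprop-1-en-1-yl]-2-oxo-5-(propan-2-yl)cyclohexane-1-carboxylate
Product: 15 tert-butyl (1S,5R,6S)-6-[(1E)-3-tert-butoxy-2-(hydroxymethyl)-3-oxoprop-1-en-1-yl]-2-oxo-5-(propan-2-yl)cyclohexane-1-carboxylate
Conditions: HF·pyridine, pyridine/THF, 0 °C to rt
Reagents that add atoms: none
Why: fluoride-mediated cleavage of the silyl ether under buffered conditions that should spare both tert-butyl esters and the β-keto ester.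

**Step 8**
Reactants: 15 tert-butyl (1S,5R,6S)-6-[(1E)-3-tert-butoxy-2-(hydroxymethyl)-3-oxoprop-1-en-1-yl]-2-oxo-5-(propan-2-yl)cyclohexane-1-carboxylate
Product: 17 tert-butyl (5aS,6R,9aS)-1,9-dioxo-6-(propan-2-yl)-1,3,5a,6,7,8,9,9a-octahydro-2-benzoxepine-4-carboxylate, via acylketene 16 (not isolated)
Conditions: toluene (0.005 M), 110 °C, 4 Å MS
Reagents that add atoms: none
Why: thermal loss of tert-butanol from the β-keto tert-butyl ester gives the acylketene, which the cis-disposed allylic hydroxyl should capture in a 7-exo-dig addition (acylketene lactonisation); the conjugated tert-butyl ester is not a β-keto ester and stays, and C9a is re-protonated to the more stable trans ring fusion.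

**Step 9**
Reactants: 17 tert-butyl (5aS,6R,9aS)-1,9-dioxo-6-(propan-2-yl)-1,3,5a,6,7,8,9,9a-octahydro-2-benzoxepine-4-carboxylate
Product: 18 tert-butyl (5aS,6R,9aS)-9-methylidene-1-oxo-6-(propan-2-yl)-1,3,5a,6,7,8,9,9a-octahydro-2-benzoxepine-4-carboxylate
Conditions: Zn, CH2Br2, TiCl4, THF, 0 °C (aged reagent); then 17, CH2Cl2, rt
Reagents that add atoms: dibromomethane, BrCBr
Why: Takai–Lombardo methylenation, a non-basic reagent chosen for easily enolised ketones and inert to esters and lactones, should convert only the C9 ketone and leave C9a as it is.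

**Step 10**
Reactants: 18 tert-butyl (5aS,6R,9aS)-9-methylidene-1-oxo-6-(propan-2-yl)-1,3,5a,6,7,8,9,9a-octahydro-2-benzoxepine-4-carboxylate
Product: 20 (5aS,6R,9aS)-9-methylidene-1-oxo-6-(propan-2-yl)-1,3,5a,6,7,8,9,9a-octahydro-2-benzoxepine-4-carboxylic acid, via trimethylsilyl ester 19 (not isolated)
Conditions: TMSOTf, 2,6-lutidine, CH2Cl2, 0 °C to rt; then pH 4 aqueous buffer
Reagents that add atoms: none
Why: silyl triflate-mediated tert-butyl ester cleavage (the tert-butyl cation leaves as isobutene to the hindered base) followed by hydrolysis of the silyl ester; no protic acid is present, so the acid-sensitive 1,1-disubstituted alkene should survive.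

**Step 11**
Reactants: 9 tert-butyl (2E,4E)-2-({[tert-butyl(diphenyl)silyl]oxy}methyl)-5-formyl-6-methylhepta-2,4-dienoate; 10 tert-butyl 3-oxobutanoate
Product: 23 tert-butyl (1R,5R,6R)-6-[(1E)-3-tert-butoxy-2-({[tert-butyl(diphenyl)silyl]oxy}methyl)-3-oxoprop-1-en-1-yl]-2-oxo-5-(propan-2-yl)cyclohex-3-ene-1-carboxylate, via Michael adduct aldehyde 21 (not isolated), via aldol 22 (not isolated)
Conditions: 9-amino-9-deoxy-epi-quinidine (20 mol%), TFA (40 mol%), 10 (1.5 equiv), toluene, 40 °C; then 4 Å MS, 60 °C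
Reagents that add atoms: none
Why: the same Michael/aldol condensation as in step 5, in which the pseudo-enantiomeric catalyst shields the other face of the iminium ion, so that C5a and, after equilibration of C6 and C9a, the whole ring should form in the mirror-image sense.

**Step 12**
Reactants: 23 tert-butyl (1R,5R,6R)-6-[(1E)-3-tert-butoxy-2-({[tert-butyl(diphenyl)silyl]oxy}methyl)-3-oxoprop-1-en-1-yl]-2-oxo-5-(propan-2-yl)cyclohex-3-ene-1-carboxylate
Product: 24 tert-butyl (1R,5S,6R)-6-[(1E)-3-tert-butoxy-2-({[tert-butyl(diphenyl)silyl]oxy}methyl)-3-oxoprop-1-en-1-yl]-2-oxo-5-(propan-2-yl)cyclohexane-1-carboxylate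
Conditions: H2 (3 atm), RhCl(PPh3)3 (5 mol%), benzene, rt
Reagents that add atoms: none
Why: chemoselective homogeneous hydrogenation of the ring alkene, as in step 6.

**Step 13**
Reactants: 24 tert-butyl (1R,5S,6R)-6-[(1E)-3-tert-butoxy-2-({[tert-butyl(diphenyl)silyl]oxy}methyl)-3-oxoprop-1-en-1-yl]-2-oxo-5-(propan-2-yl)cyclohexane-1-carboxylate
Product: 25 tert-butyl (1R,5S,6R)-6-[(1E)-3-tert-butoxy-2-(hydroxymethyl)-3-oxoprop-1-en-1-yl]-2-oxo-5-(propan-2-yl)cyclohexane-1-carboxylate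
Conditions: HF·pyridine, pyridine/THF, 0 °C to rt
Reagents that add atoms: none
Why: fluoride-mediated desilylation, as in step 7.

**Step 14**
Reactants: 25 tert-butyl (1R,5S,6R)-6-[(1E)-3-tert-butoxy-2-(hydroxymethyl)-3-oxoprop-1-en-1-yl]-2-oxo-5-(propan-2-yl)cyclohexane-1-carboxylate
Product: 27 tert-butyl (5aR,6S,9aR)-1,9-dioxo-6-(propan-2-yl)-1,3,5a,6,7,8,9,9a-octahydro-2-benzoxepine-4-carboxylate, via acylketene 26 (not isolated)
Conditions: toluene (0.005 M), 110 °C, 4 Å MS
Reagents that add atoms: none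
Why: acylketene lactonisation as in step 8, C9a again settling in the trans-fused arrangement.

**Step 15**
Reactants: 27 tert-butyl (5aR,6S,9aR)-1,9-dioxo-6-(propan-2-yl)-1,3,5a,6,7,8,9,9a-octahydro-2-benzoxepine-4-carboxylate
Product: 28 tert-butyl (5aR,6S,9aR)-9-methylidene-1-oxo-6-(propan-2-yl)-1,3,5a,6,7,8,9,9a-octahydro-2-benzoxepine-4-carboxylate
Conditions: Zn, CH2Br2, TiCl4, THF, 0 °C (aged reagent); then 27, CH2Cl2, rt
Reagents that add atoms: dibromomethane, BrCBr
Why: Takai–Lombardo methylenation of the enolisable ketone, as in step 9.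

**Step 16**
Reactants: 28 tert-butyl (5aR,6S,9aR)-9-methylidene-1-oxo-6-(propan-2-yl)-1,3,5a,6,7,8,9,9a-octahydro-2-benzoxepine-4-carboxylate
Product: 29 tert-butyl (5aR,6S,9R,9aR)-9-hydroxy-9-(hydroxymethyl)-1-oxo-6-(propan-2-yl)-1,3,5a,6,7,8,9,9a-octahydro-2-benzoxepine-4-carboxylate
Conditions: OsO4 (2 mol%), NMO, acetone/H2O (4:1), rt
Reagents that add atoms: osmium tetroxide, O=[Os](=O)(=O)=O; N-methylmorpholine N-oxide, C[N+]1([O-])CCOCC1; water, O
Why: Upjohn dihydroxylation, in which only the electron-rich exocyclic alkene should react and the bulky reagent should approach along the equatorial direction (the face next to the axial hydrogens on C8 and C9a, away from the 1,3-diaxial hydrogens on C5a and C7), placing the tertiary hydroxyl equatorial and the CH2OH axial, that is (9R).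

**Step 17**
Reactants: 20 (5aS,6R,9aS)-9-methylidene-1-oxo-6-(propan-2-yl)-1,3,5a,6,7,8,9,9a-octahydro-2-benzoxepine-4-carboxylic acid; 29 tert-butyl (5aR,6S,9R,9aR)-9-hydroxy-9-(hydroxymethyl)-1-oxo-6-(propan-2-yl)-1,3,5a,6,7,8,9,9a-octahydro-2-benzoxepine-4-carboxylate
Product: 31 tert-butyl (5aR,6S,9R,9aR)-9-hydroxy-9-({[(5aS,6R,9aS)-9-methylidene-1-oxo-6-(propan-2-yl)-1,3,5a,6,7,8,9,9a-octahydro-2-benzoxepine-4-carbonyl]oxy}methyl)-1-oxo-6-(propan-2-yl)-1,3,5a,6,7,8,9,9a-octahydro-2-benzoxepine-4-carboxylate, via mixed anhydride 30 (not isolated)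
Conditions: 2,4,6-Cl3C6H2COCl, Et3N, THF, rt; then 29, DMAP, toluene, rt
Reagents that add atoms: none
Why: Yamaguchi esterification, in which the mixed anhydride of 20 should acylate the primary hydroxyl of 29 while the tertiary hydroxyl stays free.

**Step 18**
Reactants: 31 tert-butyl (5aR,6S,9R,9aR)-9-hydroxy-9-({[(5aS,6R,9aS)-9-methylidene-1-oxo-6-(propan-2-yl)-1,3,5a,6,7,8,9,9a-octahydro-2-benzoxepine-4-carbonyl]oxy}methyl)-1-oxo-6-(propan-2-yl)-1,3,5a,6,7,8,9,9a-octahydro-2-benzoxepine-4-carboxylate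
Product: 33 (5aR,6S,9R,9aR)-9-hydroxy-9-({[(5aS,6R,9aS)-9-methylidene-1-oxo-6-(propan-2-yl)-1,3,5a,6,7,8,9,9a-octahydro-2-benzoxepine-4-carbonyl]oxy}methyl)-1-oxo-6-(propan-2-yl)-1,3,5a,6,7,8,9,9a-octahydro-2-benzoxepine-4-carboxylic acid, via bis(trimethylsilyl) derivative 32 (not isolated)
Conditions: TMSOTf, 2,6-lutidine, CH2Cl2, 0 °C; then 10% aqueous citric acid/THF, rt
Reagents that add atoms: none
Why: silyl triflate-mediated tert-butyl ester cleavage as in step 10, the tertiary hydroxyl being silylated in passing and freed again, together with the silyl ester, in the mild acidic work-up; the exocyclic alkene, both lactones and the primary alkyl ester should be untouched.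

**Step 19**
Reactants: 33 (5aR,6S,9R,9aR)-9-hydroxy-9-({[(5aS,6R,9aS)-9-methylidene-1-oxo-6-(propan-2-yl)-1,3,5a,6,7,8,9,9a-octahydro-2-benzoxepine-4-carbonyl]oxy}methyl)-1-oxo-6-(propan-2-yl)-1,3,5a,6,7,8,9,9a-octahydro-2-benzoxepine-4-carboxylic acid
Product: 34 (5aR,6S,9R,9aR)-9-hydroxy-9-({[(5aS,6R,9S,9aS)-9-hydroxy-9-(hydroxymethyl)-1-oxo-6-(propan-2-yl)-1,3,5a,6,7,8,9,9a-octahydro-2-benzoxepine-4-carbonyl]oxy}methyl)-1-oxo-6-(propan-2-yl)-1,3,5a,6,7,8,9,9a-octahydro-2-benzoxepine-4-carboxylic acid (target)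
Conditions: OsO4 (5 mol%), NMO, acetone/H2O (4:1), rt
Reagents that add atoms: osmium tetroxide, O=[Os](=O)(=O)=O; N-methylmorpholine N-oxide, C[N+]1([O-])CCOCC1; water, O
Why: Upjohn dihydroxylation of the one remaining electron-rich alkene with the same equatorial-face preference as in step 16, here giving (9S); the sensitive diol is made last and under neutral conditions.

**Compound list**

1 | tert-butyl 2-(diethoxyphosphoryl)acetate | CCOP(=O)(CC(=O)OC(C)(C)C)OCC | starting material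
2 | formaldehyde (37% aqueous) | C=O | starting material
3 | 2,2-dimethoxyacetaldehyde (60% aqueous) | COC(OC)C=O | starting material
4 | tert-butyl 2-(diethoxyphosphoryl)-3-hydroxypropanoate (racemic) | CCOP(=O)(OCC)C(CO)C(=O)OC(C)(C)C | intermediate
5 | tert-butyl (2E)-2-(hydroxymethyl)-4,4-dimethoxybut-2-enoate | COC(OC)/C=C(\CO)C(=O)OC(C)(C)C | intermediate
6 | tert-butyl (2E)-2-({[tert-butyl(diphenyl)silyl]oxy}methyl)-4,4-dimethoxybut-2-enoate | COC(OC)/C=C(\CO[Si](c1ccccc1)(c2ccccc2)C(C)(C)C)C(=O)OC(C)(C)C | intermediate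
7 | tert-butyl (2E)-2-({[tert-butyl(diphenyl)silyl]oxy}methyl)-4-oxobut-2-enoate | O=C/C=C(\CO[Si](c1ccccc1)(c2ccccc2)C(C)(C)C)C(=O)OC(C)(C)C | intermediate
8 | 3-methylbutanal | CC(C)CC=O | starting material
9 | tert-butyl (2E,4E)-2-({[tert-butyl(diphenyl)silyl]oxy}methyl)-5-formyl-6-methylhepta-2,4-dienoate | CC(C)/C(C=O)=C\C=C(/CO[Si](c1ccccc1)(c2ccccc2)C(C)(C)C)C(=O)OC(C)(C)C | intermediate
10 | tert-butyl 3-oxobutanoate | CC(=O)CC(=O)OC(C)(C)C | starting material
11 | di-tert-butyl (2E,4R)-5-acetyl-2-({[tert-butyl(diphenyl)silyl]oxy}methyl)-4-(3-methyl-1-oxobutan-2-yl)hex-2-enedioate (epimers at C5 and at the formyl-bearing carbon) | CC(C)C(C=O)[C@@H](/C=C(\CO[Si](c1ccccc1)(c2ccccc2)C(C)(C)C)C(=O)OC(C)(C)C)C(C(C)=O)C(=O)OC(C)(C)C | intermediate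
12 | aldol from 11: the 4-hydroxy-2-oxocyclohexane-1-carboxylate with ring substituents at C1, C5 and C6 as in 13, both hydroxyl epimers | CC(C)[C@H]1C(O)CC(=O)[C@@H](C(=O)OC(C)(C)C)[C@@H]1/C=C(\CO[Si](c2ccccc2)(c3ccccc3)C(C)(C)C)C(=O)OC(C)(C)C | intermediate
13 | tert-butyl (1S,5S,6S)-6-[(1E)-3-tert-butoxy-2-({[tert-butyl(diphenyl)silyl]oxy}methyl)-3-oxoprop-1-en-1-yl]-2-oxo-5-(propan-2-yl)cyclohex-3-ene-1-carboxylate | CC(C)[C@H]1C=CC(=O)[C@@H](C(=O)OC(C)(C)C)[C@@H]1/C=C(\CO[Si](c2ccccc2)(c3ccccc3)C(C)(C)C)C(=O)OC(C)(C)C | intermediate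
14 | tert-butyl (1S,5R,6S)-6-[(1E)-3-tert-butoxy-2-({[tert-butyl(diphenyl)silyl]oxy}methyl)-3-oxoprop-1-en-1-yl]-2-oxo-5-(propan-2-yl)cyclohexane-1-carboxylate | CC(C)[C@H]1CCC(=O)[C@@H](C(=O)OC(C)(C)C)[C@@H]1/C=C(\CO[Si](c2ccccc2)(c3ccccc3)C(C)(C)C)C(=O)OC(C)(C)C | intermediate
15 | tert-butyl (1S,5R,6S)-6-[(1E)-3-tert-butoxy-2-(hydroxymethyl)-3-oxoprop-1-en-1-yl]-2-oxo-5-(propan-2-yl)cyclohexane-1-carboxylate | CC(C)[C@H]1CCC(=O)[C@@H](C(=O)OC(C)(C)C)[C@@H]1/C=C(\CO)C(=O)OC(C)(C)C | intermediate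
16 | tert-butyl (2E)-2-(hydroxymethyl)-3-[(1S,6R)-3-oxo-2-(oxomethylidene)-6-(propan-2-yl)cyclohexyl]prop-2-enoate (acylketene) | CC(C)[C@H]1CCC(=O)C(=C=O)[C@@H]1/C=C(\CO)C(=O)OC(C)(C)C | intermediate
17 | tert-butyl (5aS,6R,9aS)-1,9-dioxo-6-(propan-2-yl)-1,3,5a,6,7,8,9,9a-octahydro-2-benzoxepine-4-carboxylate | CC(C)[C@H]1CCC(=O)[C@H]2C(=O)OCC(C(=O)OC(C)(C)C)=C[C@H]12 | intermediate
18 | tert-butyl (5aS,6R,9aS)-9-methylidene-1-oxo-6-(propan-2-yl)-1,3,5a,6,7,8,9,9a-octahydro-2-benzoxepine-4-carboxylate | CC(C)[C@H]1CCC(=C)[C@H]2C(=O)OCC(C(=O)OC(C)(C)C)=C[C@H]12 | intermediate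
19 | trimethylsilyl (5aS,6R,9aS)-9-methylidene-1-oxo-6-(propan-2-yl)-1,3,5a,6,7,8,9,9a-octahydro-2-benzoxepine-4-carboxylate | CC(C)[C@H]1CCC(=C)[C@H]2C(=O)OCC(C(=O)O[Si](C)(C)C)=C[C@H]12 | intermediate
20 | (5aS,6R,9aS)-9-methylidene-1-oxo-6-(propan-2-yl)-1,3,5a,6,7,8,9,9a-octahydro-2-benzoxepine-4-carboxylic acid | CC(C)[C@H]1CCC(=C)[C@H]2C(=O)OCC(C(=O)O)=C[C@H]12 | intermediate
21 | di-tert-butyl (2E,4S)-5-acetyl-2-({[tert-butyl(diphenyl)silyl]oxy}methyl)-4-(3-methyl-1-oxobutan-2-yl)hex-2-enedioate (epimers at C5 and at the formyl-bearing carbon) | CC(C)C(C=O)[C@H](/C=C(\CO[Si](c1ccccc1)(c2ccccc2)C(C)(C)C)C(=O)OC(C)(C)C)C(C(C)=O)C(=O)OC(C)(C)C | intermediate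
22 | aldol from 21: the 4-hydroxy-2-oxocyclohexane-1-carboxylate with ring substituents at C1, C5 and C6 as in 23, both hydroxyl epimers | CC(C)[C@@H]1C(O)CC(=O)[C@H](C(=O)OC(C)(C)C)[C@H]1/C=C(\CO[Si](c2ccccc2)(c3ccccc3)C(C)(C)C)C(=O)OC(C)(C)C | intermediate
23 | tert-butyl (1R,5R,6R)-6-[(1E)-3-tert-butoxy-2-({[tert-butyl(diphenyl)silyl]oxy}methyl)-3-oxoprop-1-en-1-yl]-2-oxo-5-(propan-2-yl)cyclohex-3-ene-1-carboxylate | CC(C)[C@@H]1C=CC(=O)[C@H](C(=O)OC(C)(C)C)[C@H]1/C=C(\CO[Si](c2ccccc2)(c3ccccc3)C(C)(C)C)C(=O)OC(C)(C)C | intermediate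
24 | tert-butyl (1R,5S,6R)-6-[(1E)-3-tert-butoxy-2-({[tert-butyl(diphenyl)silyl]oxy}methyl)-3-oxoprop-1-en-1-yl]-2-oxo-5-(propan-2-yl)cyclohexane-1-carboxylate | CC(C)[C@@H]1CCC(=O)[C@H](C(=O)OC(C)(C)C)[C@H]1/C=C(\CO[Si](c2ccccc2)(c3ccccc3)C(C)(C)C)C(=O)OC(C)(C)C | intermediate
25 | tert-butyl (1R,5S,6R)-6-[(1E)-3-tert-butoxy-2-(hydroxymethyl)-3-oxoprop-1-en-1-yl]-2-oxo-5-(propan-2-yl)cyclohexane-1-carboxylate | CC(C)[C@@H]1CCC(=O)[C@H](C(=O)OC(C)(C)C)[C@H]1/C=C(\CO)C(=O)OC(C)(C)C | intermediate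
26 | tert-butyl (2E)-2-(hydroxymethyl)-3-[(1R,6S)-3-oxo-2-(oxomethylidene)-6-(propan-2-yl)cyclohexyl]prop-2-enoate (acylketene) | CC(C)[C@@H]1CCC(=O)C(=C=O)[C@H]1/C=C(\CO)C(=O)OC(C)(C)C | intermediate
27 | tert-butyl (5aR,6S,9aR)-1,9-dioxo-6-(propan-2-yl)-1,3,5a,6,7,8,9,9a-octahydro-2-benzoxepine-4-carboxylate | CC(C)[C@@H]1CCC(=O)[C@@H]2C(=O)OCC(C(=O)OC(C)(C)C)=C[C@@H]12 | intermediate
28 | tert-butyl (5aR,6S,9aR)-9-methylidene-1-oxo-6-(propan-2-yl)-1,3,5a,6,7,8,9,9a-octahydro-2-benzoxepine-4-carboxylate | CC(C)[C@@H]1CCC(=C)[C@@H]2C(=O)OCC(C(=O)OC(C)(C)C)=C[C@@H]12 | intermediate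
29 | tert-butyl (5aR,6S,9R,9aR)-9-hydroxy-9-(hydroxymethyl)-1-oxo-6-(propan-2-yl)-1,3,5a,6,7,8,9,9a-octahydro-2-benzoxepine-4-carboxylate | CC(C)[C@@H]1CC[C@](O)(CO)[C@@H]2C(=O)OCC(C(=O)OC(C)(C)C)=C[C@@H]12 | intermediate
30 | (5aS,6R,9aS)-9-methylidene-1-oxo-6-(propan-2-yl)-1,3,5a,6,7,8,9,9a-octahydro-2-benzoxepine-4-carboxylic 2,4,6-trichlorobenzoic anhydride | CC(C)[C@H]1CCC(=C)[C@H]2C(=O)OCC(C(=O)OC(=O)c3c(Cl)cc(Cl)cc3Cl)=C[C@H]12 | intermediate
31 | tert-butyl (5aR,6S,9R,9aR)-9-hydroxy-9-({[(5aS,6R,9aS)-9-methylidene-1-oxo-6-(propan-2-yl)-1,3,5a,6,7,8,9,9a-octahydro-2-benzoxepine-4-carbonyl]oxy}methyl)-1-oxo-6-(propan-2-yl)-1,3,5a,6,7,8,9,9a-octahydro-2-benzoxepine-4-carboxylate | CC(C)[C@H]1CCC(=C)[C@H]2C(=O)OCC(C(=O)OC[C@@]3(O)CC[C@@H](C(C)C)[C@@H]4C=C(C(=O)OC(C)(C)C)COC(=O)[C@H]43)=C[C@H]12 | intermediate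
32 | trimethylsilyl ester and 9-O-trimethylsilyl ether of acid 33 | CC(C)[C@H]1CCC(=C)[C@H]2C(=O)OCC(C(=O)OC[C@@]3(O[Si](C)(C)C)CC[C@@H](C(C)C)[C@@H]4C=C(C(=O)O[Si](C)(C)C)COC(=O)[C@H]43)=C[C@H]12 | intermediate
33 | (5aR,6S,9R,9aR)-9-hydroxy-9-({[(5aS,6R,9aS)-9-methylidene-1-oxo-6-(propan-2-yl)-1,3,5a,6,7,8,9,9a-octahydro-2-benzoxepine-4-carbonyl]oxy}methyl)-1-oxo-6-(propan-2-yl)-1,3,5a,6,7,8,9,9a-octahydro-2-benzoxepine-4-carboxylic acid | CC(C)[C@H]1CCC(=C)[C@H]2C(=O)OCC(C(=O)OC[C@@]3(O)CC[C@@H](C(C)C)[C@@H]4C=C(C(=O)O)COC(=O)[C@H]43)=C[C@H]12 | intermediate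
34 | (5aR,6S,9R,9aR)-9-hydroxy-9-({[(5aS,6R,9S,9aS)-9-hydroxy-9-(hydroxymethyl)-1-oxo-6-(propan-2-yl)-1,3,5a,6,7,8,9,9a-octahydro-2-benzoxepine-4-carbonyl]oxy}methyl)-1-oxo-6-(propan-2-yl)-1,3,5a,6,7,8,9,9a-octahydro-2-benzoxepine-4-carboxylic acid | CC(C)[C@H]1CC[C@@](O)(CO)[C@H]2C(=O)OCC(C(=O)OC[C@@]3(O)CC[C@@H](C(C)C)[C@@H]4C=C(C(=O)O)COC(=O)[C@H]43)=C[C@H]12 | target

**Step count and risks**

Total step count: 19. Longest linear sequence: 13 steps (steps 1–10, then 17–19; the branch through steps 11–16 is equally long).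

The three steps most likely to fail:

1. Step 5 (and its mirror-image twin, step 11). Iminium formation from the hindered α-branched dienal may be slow, so that conversion and face discrimination suffer, and equilibration at C6 may be incomplete. Fallback: 9 and 10 are condensed without chiral control (piperidinium acetate, toluene, 60 °C, the classical amine-catalysed Michael/aldol condensation under equilibrating conditions), which gives 13 and 23 together as the racemate. The two are separated by preparative chromatography on a chiral stationary phase. Because the target contains one half of each handedness, both antipodes are used, and the route is rejoined at 13 (step 6) and at 23 (step 12). The fallback makes no compound outside the list (F0).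

2. Step 9 (and its twin, step 15). The titanium reagent may enolise the β-keto lactone to a chelated enolate instead of transferring the methylene group. Fallback: the enolisation is used instead of fought. From 17, NaH and PhNTf2 in THF give the enol triflate F1. Coupling with Me3SiCH2MgCl and Pd(PPh3)4 in THF gives the allylsilane F2. Fluoride (TBAF, AcOH, THF) removes silicon, and the resulting dienolate is protonated at C9a to give the exocyclic alkene with the more stable trans ring fusion, which is 18. In the mirror-image series the same three operations lead from 27 through the enol triflate F3 and the allylsilane F4 to 28.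

3. Step 16 (the same operation returns as step 19). Facial selectivity of the osmylation of the exocyclic alkene may be poor, giving the C9 epimer. Fallback: anti addition in two steps with the complementary facial preference. From 28, mCPBA (NaHCO3, CH2Cl2) should attack along the axial direction, as peracids do with methylenecyclohexanes, to give the spiro-epoxide F5. Dilute HClO4 in THF/H2O at 0 °C then opens it at the tertiary carbon with inversion, which puts the tertiary hydroxyl equatorial and gives 29. In the same way 33 would go through the spiro-epoxide F6 to 34.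

**Further compounds**

F0 | step 5 | none | none
F1 | step 9 | tert-butyl (5aS,6R)-1-oxo-6-(propan-2-yl)-9-{[(trifluoromethyl)sulfonyl]oxy}-1,3,5a,6,7,8-hexahydro-2-benzoxepine-4-carboxylate | CC(C)[C@H]1CCC(OS(=O)(=O)C(F)(F)F)=C2C(=O)OCC(C(=O)OC(C)(C)C)=C[C@H]12
F2 | step 9 | tert-butyl (5aS,6R)-1-oxo-6-(propan-2-yl)-9-[(trimethylsilyl)methyl]-1,3,5a,6,7,8-hexahydro-2-benzoxepine-4-carboxylate | CC(C)[C@H]1CCC(C[Si](C)(C)C)=C2C(=O)OCC(C(=O)OC(C)(C)C)=C[C@H]12
F3 | step 9 | tert-butyl (5aR,6S)-1-oxo-6-(propan-2-yl)-9-{[(trifluoromethyl)sulfonyl]oxy}-1,3,5a,6,7,8-hexahydro-2-benzoxepine-4-carboxylate | CC(C)[C@@H]1CCC(OS(=O)(=O)C(F)(F)F)=C2C(=O)OCC(C(=O)OC(C)(C)C)=C[C@@H]12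
F4 | step 9 | tert-butyl (5aR,6S)-1-oxo-6-(propan-2-yl)-9-[(trimethylsilyl)methyl]-1,3,5a,6,7,8-hexahydro-2-benzoxepine-4-carboxylate | CC(C)[C@@H]1CCC(C[Si](C)(C)C)=C2C(=O)OCC(C(=O)OC(C)(C)C)=C[C@@H]12
F5 | step 16 | tert-butyl (5aR,6S,9S,9aR)-1-oxo-6-(propan-2-yl)-3,5a,6,7,8,9a-hexahydro-1H-spiro[2-benzoxepine-9,2'-oxirane]-4-carboxylate | CC(C)[C@@H]1CC[C@@]3(CO3)[C@@H]2C(=O)OCC(C(=O)OC(C)(C)C)=C[C@@H]12
F6 | step 16 | (5aR,6S,9R,9aR)-9-hydroxy-1-oxo-9-({[(5aS,6R,9R,9aS)-1-oxo-6-(propan-2-yl)-3,5a,6,7,8,9a-hexahydro-1H-spiro[2-benzoxepine-9,2'-oxirane]-4-carbonyl]oxy}methyl)-6-(propan-2-yl)-1,3,5a,6,7,8,9,9a-octahydro-2-benzoxepine-4-carboxylic acid | CC(C)[C@H]1CC[C@]5(CO5)[C@H]2C(=O)OCC(C(=O)OC[C@@]3(O)CC[C@@H](C(C)C)[C@@H]4C=C(C(=O)O)COC(=O)[C@H]43)=C[C@H]12
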